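**Retrosynthetic overview**

Locants (tricyclo[5.3.1.0^1,5]undec-8-ene): C1 quaternary bridgehead, C2 (CHO), C3, C4, C5 ring-fusion CH, C6 (CH3, CH2OH), C7 bridgehead CH, C8 (CO2H)=C9, C10 (O-acyl), C11 CH2 bridge. Ring A = cyclopentane C1–C5, ring B = C1/C5/C6/C7/C11, ring C = cyclohexene C1/C11/C7/C8/C9/C10.
Last disconnections: the C10–O ester (Yamaguchi esterification with a Wittig-derived (9Z)-16-silyloxyhexadec-9-enoic acid) and one acidic global deprotection (acetal, two silyl ethers, tert-butyl ester).
Key disconnection: C9–C10 and C7–C11 in one operation, a [3+3] closure of ring C that also closes ring B. The enabling feature is that ring C is a 4-hydroxy-2-enoate: C7–C8(CO2H)=C9 is the three-carbon unit of a 2-(sulfonylmethyl)acrylate, while C10 (carbinol) and C11 (CH2) both sit on the quaternary C1, so they can be an aldehyde and a borylmethyl group on one carbon.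
The key precursor is therefore a ring A cyclopentane carrying CHO and CH2B(pin) on C1 and the (Z)-2-(phenylsulfonylmethyl)enoate arm on C6. Its stereocentres come from an asymmetric Michael addition (C5, C6), a face-selective hydrogenation (C2) and an ester enolate alkylation (C1).
Ring order: ring A (from the starting keto ester) → transient cycloheptene C1–C5–C6–C7–C8–C9–C10 (C9–C10) → rings B and C together (C7–C11).

Key step: step 16

Remark (assumption): the stereodescriptors are taken exactly as written; they put C10, C6 and the formyl carbon on C2 mutually cis on ring A and C11 trans to them (C4 endo, H-5 exo), so ring A is cis-fused to the seven-membered ring and trans-fused to ring B, and the route is built for this arrangement.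

**Route**

Step 1
Reactants: 1 methyl 2-oxocyclopentane-1-carboxylate
Product: 3 methyl 5-oxocyclopent-1-ene-1-carboxylate, via α-phenylselanyl keto ester 2 (not isolated)
Conditions: PhSeCl, pyridine, CH2Cl2, 0 °C; then 30% H2O2, 0 °C → rt; used at once
Reagents that add atoms: none
Why: α-Selenenylation of the β-keto ester followed by oxidation and syn-elimination of the selenoxide (selenoxide elimination) should give the doubly activated enone; no stereocentre is formed.

Step 2
Reactants: 3 methyl 5-oxocyclopent-1-ene-1-carboxylate; 4 ethyl 2-cyanopropanoate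
Product: 5 methyl 5-(2-cyano-1-ethoxy-1-oxopropan-2-yl)-2-oxocyclopentane-1-carboxylate (ring carbon and quaternary carbon as in the SMILES; keto ester carbon epimeric)
Conditions: cinchona-alkaloid-derived bifunctional squaramide (5 mol %, pseudo-enantiomer chosen for the configuration shown), toluene, −40 °C
Reagents that add atoms: none
Why: Organocatalytic asymmetric Michael addition of an α-substituted cyanoacetate to an alkylidene β-keto ester; the catalyst should hold the chelating 1,3-dicarbonyl of 3 and the cyano-ester enolate so that one face of the ring β-carbon (future C5) and one face of the prochiral nucleophile (future C6) react, while the keto ester carbon between them stays epimerisable.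

Step 3
Reactants: 5 Michael adduct
Product: 6 methyl 5-(2-cyano-1-ethoxy-1-oxopropan-2-yl)-2-(trifluoromethylsulfonyloxy)cyclopent-1-ene-1-carboxylate
Conditions: Tf2O, i-Pr2NEt, CH2Cl2, −78 °C
Reagents that add atoms: trifluoromethanesulfonic anhydride, O=S(=O)(OS(=O)(=O)C(F)(F)F)C(F)(F)F
Why: O-Sulfonylation of the β-keto ester enol (enol triflate formation) fixes the double bond between future C1 and C2 and makes C2 a cross-coupling site; C5 and C6 are untouched.

Step 4
Reactants: 6 enol triflate
Product: 7 methyl 5-(2-cyano-1-ethoxy-1-oxopropan-2-yl)-2-formylcyclopent-1-ene-1-carboxylate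
Conditions: Pd(PPh3)4 (5 mol %), CO (3 bar), Bu3SnH (slow addition), THF, 50 °C
Reagents that add atoms: carbon monoxide, [C-]#[O+]
Why: Pd-catalysed reductive carbonylation (formylation) of a vinyl triflate: oxidative addition, CO insertion and hydride transfer from tin to the acyl–palladium intermediate should install the future formyl carbon on C2.

Step 5
Reactants: 7 enal
Product: 8 methyl 5-(2-cyano-1-ethoxy-1-oxopropan-2-yl)-2-(dimethoxymethyl)cyclopent-1-ene-1-carboxylate
Conditions: HC(OMe)3, MeOH, PPTS (cat.), rt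
Reagents that add atoms: trimethyl orthoformate, COC(OC)OC
Why: Acid-catalysed acetalisation with orthoformate as water scavenger masks the C2 formyl group at its final oxidation level for the rest of the route.

Step 6
Reactants: 8 acetal enoate
Product: 9 methyl 2-(2-cyano-1-ethoxy-1-oxopropan-2-yl)-5-(dimethoxymethyl)cyclopentane-1-carboxylate, all three ring substituents cis
Conditions: H2 (50 bar), Pd/C (10 wt %), EtOAc, 40 °C
Reagents that add atoms: none
Why: Heterogeneous syn-hydrogenation of the tetrasubstituted enoate; hydrogen should be delivered to the face opposite the quaternary side chain on C5, which places ester, acetal and side chain all cis and sets C2 (C1 is re-made in step 9).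

Step 7
Reactants: 9 all-cis cyano diester
Product: 10 methyl 2-(2-cyano-1-hydroxypropan-2-yl)-5-(dimethoxymethyl)cyclopentane-1-carboxylate, all-cis
Conditions: NaBH4, EtOH, 0 °C → rt
Reagents that add atoms: none
Why: Chemoselective borohydride reduction of the cyano-activated ethyl ester (the flanked, unactivated methyl ester and the nitrile should not react) turns one arm of C6 into the future CH2OH.

Step 8
Reactants: 10 hydroxy nitrile
Product: 11 methyl 2-[1-(tert-butyldimethylsilyloxy)-2-cyanopropan-2-yl]-5-(dimethoxymethyl)cyclopentane-1-carboxylate, all-cis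
Conditions: TBSCl, imidazole, DMF, rt
Reagents that add atoms: tert-butyldimethylsilyl chloride, C[Si](C)(Cl)C(C)(C)C
Why: Standard silylation of the primary alcohol protects the C6 hydroxymethyl arm against the bases and hydrides that follow.

Step 9
Reactants: 11 silyl ether
Product: 13 methyl 2-[1-(tert-butyldimethylsilyloxy)-2-cyanopropan-2-yl]-5-(dimethoxymethyl)-1-[(4,4,5,5-tetramethyl-1,3,2-dioxaborolan-2-yl)methyl]cyclopentane-1-carboxylate (ester cis and borylmethyl trans to both ring neighbours), via lithium ester enolate 12 (not isolated)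
Conditions: LiN(i-Pr)2, THF, −78 → −40 °C; then ICH2B(pin), DMPU, −78 → 0 °C
Reagents that add atoms: 2-(iodomethyl)-4,4,5,5-tetramethyl-1,3,2-dioxaborolane, ICB1OC(C)(C)C(C)(C)O1
Why: Ester enolate alkylation with an α-boryl alkyl iodide; the planar enolate at C1 should be attacked on the face anti to its two cis neighbours, so the borylmethyl group (future C11) ends trans to them and the ester (future C10) cis, creating the quaternary centre C1.

Step 10
Reactants: 13 boryl ester
Product: 14 3-(tert-butyldimethylsilyloxy)-2-[3-(dimethoxymethyl)-2-(hydroxymethyl)-2-(pinacolborylmethyl)cyclopentyl]-2-methylpropanenitrile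
Conditions: LiBH4, THF, MeOH (1 equiv), 0 → 40 °C
Reagents that add atoms: none
Why: Borohydride reduction of the neopentyl methyl ester to the primary alcohol; nitrile, boronic ester, silyl ether and acetal are not reduced by LiBH4.

Step 11
Reactants: 14 primary alcohol
Product: 15 triethylsilyl ether of 14
Conditions: Et3SiCl, imidazole, CH2Cl2, 0 °C
Reagents that add atoms: chlorotriethylsilane, CC[Si](Cl)(CC)CC
Why: Silylation with the more labile triethylsilyl group marks the future C10 oxygen for oxidative removal in the presence of the tert-butyldimethylsilyl ether.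

Step 12
Reactants: 15 bis-silyl ether nitrile
Product: 17 3-(tert-butyldimethylsilyloxy)-2-[3-(dimethoxymethyl)-2-(pinacolborylmethyl)-2-(triethylsilyloxymethyl)cyclopentyl]-2-methylpropanal, via N-aluminated aldimine 16 (not isolated)
Conditions: i-Bu2AlH (1.5 equiv), toluene, −78 → −20 °C; then AcOH/NaOAc buffer (pH 5), SiO2
Reagents that add atoms: water, O
Why: Partial reduction of the nitrile by one hydride to the N-aluminated imine and buffered hydrolysis should give the α-quaternary aldehyde (future C7); it has no enolisable centre.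

Step 13
Reactants: 18 tert-butyl 2-(diethoxyphosphoryl)acetate
Product: 20 tert-butyl 2-(diethoxyphosphoryl)prop-2-enoate, via hydroxymethyl phosphonoacetate 19 (not isolated)
Conditions: (CH2O)n, piperidine (cat.), AcOH (cat.), toluene, 90 °C, 4 Å molecular sieves
Reagents that add atoms: formaldehyde (as paraformaldehyde), C=O
Why: Knoevenagel-type methylenation of the phosphonoacetate (aldol addition to formaldehyde, then dehydration) gives the vinylphosphonate acceptor.

Step 14
Reactants: 17 α-quaternary aldehyde; 20 tert-butyl 2-(diethoxyphosphoryl)prop-2-enoate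
Product: 22 tert-butyl (2Z)-5-(tert-butyldimethylsilyloxy)-4-[3-(dimethoxymethyl)-2-(pinacolborylmethyl)-2-(triethylsilyloxymethyl)cyclopentyl]-4-methyl-2-(phenylsulfonylmethyl)pent-2-enoate, via sodium phosphonate carbanion 21 (not isolated)
Conditions: PhSO2Na, DMSO/THF, rt → 50 °C
Reagents that add atoms: sodium benzenesulfinate, [Na+].[O-]S(=O)c1ccccc1
Why: Three-component conjugate addition/Horner–Wadsworth–Emmons olefination: sulfinate adds to the vinylphosphonate and the resulting phosphonate carbanion olefinates the aldehyde, as known for thiolate-triggered versions; the usual preference for the ester trans to the aldehyde-derived substituent should place the sulfonylmethyl group cis to C6 (Z), the geometry needed for ring closure.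

Step 15
Reactants: 22 allyl sulfone triethylsilyl ether
Product: 24 tert-butyl (2Z)-5-(tert-butyldimethylsilyloxy)-4-[3-(dimethoxymethyl)-2-formyl-2-(pinacolborylmethyl)cyclopentyl]-4-methyl-2-(phenylsulfonylmethyl)pent-2-enoate, via alkoxysulfonium chloride 23 (not isolated)
Conditions: (COCl)2, DMSO, CH2Cl2, −78 → −40 °C; then Et3N, −78 → 0 °C
Reagents that add atoms: none
Why: Swern oxidation applied directly to the primary triethylsilyl ether (the chlorosulfonium reagent cleaves the Et3Si–O bond, the tert-butyldimethylsilyl ether is retained) should liberate the non-enolisable C10 aldehyde.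

Step 16
Reactants: 24 boryl aldehyde allyl sulfone
Product: 26 tert-butyl 6-(tert-butyldimethylsilyloxymethyl)-2-(dimethoxymethyl)-10-hydroxy-6-methyltricyclo[5.3.1.0^1,5]undec-8-ene-8-carboxylate (configuration as in the target), via lithium alkoxyborate aldolate 25 (not isolated)
Conditions: LiN(SiMe3)2 (1.05 equiv), 4CzIPN (2 mol %), THF, −78 → −20 °C in the dark; then 450 nm LEDs, −20 °C → rt; aq. NH4Cl
Reagents that add atoms: none
Why: Proposed new method: LiN(SiMe3)2 deprotonates the sulfonyl-activated allylic CH2 (C9) and the carbanion adds through C9 to the non-enolisable C10 aldehyde (7-exo-trig, closing the cycloheptene C1–C5–C6–C7–C8–C9–C10); the lithium alkoxide then binds the neighbouring C11–B(pin) as a five-membered ate complex, which alone is oxidisable by photoexcited 4CzIPN, so the primary C11 radical is released only after C9–C10 exists, adds transannularly to C7, the β-carbon of the enoate (5-exo-trig; this one bond closes ring B and ring C), and the resulting C8 radical expels PhSO2• (returned as sulfinate by the reduced photocatalyst) to leave the C8=C9 double bond. Closest known reaction types: addition of α-sulfonyl carbanions to aldehydes (first stage of the Julia olefination), photoredox oxidation of Lewis-base-activated alkylboronic esters to alkyl radicals, and radical addition–β-sulfonyl fragmentation of allyl sulfones (radical allylation); coupling them through an alkoxide-gated borate is the new element. C7 can only be attacked on the face turned toward C11, so its configuration follows from the fixed C1 and C5 centres; C10 is set because ate-complex formation and ring closure both require O10 and C9 to be gauche to C11, one on each side, with C9 held on the C5 side by the tether, and because the aldol is reversible the C10 epimer that cannot do both should return to the carbanion. The step needs α-attack (C9) rather than γ-attack (C7) of the allyl sulfonyl anion, secured by charge localisation next to sulfur and by the neopentyl position of C7, and it needs radical formation after the aldol, secured by the gating and by running the base phase in the dark.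

Step 17
Reactants: 27 heptane-1,7-diol
Product: 28 7-(tert-butyldimethylsilyloxy)heptan-1-ol
Conditions: TBSCl (0.3 equiv), imidazole, DMF, rt (excess diol recovered)
Reagents that add atoms: tert-butyldimethylsilyl chloride, C[Si](C)(Cl)C(C)(C)C
Why: Statistical monosilylation of a symmetrical diol used in excess.

Step 18
Reactants: 28 mono-silylated diol
Product: 29 7-(tert-butyldimethylsilyloxy)heptanal
Conditions: TEMPO (cat.), PhI(OAc)2, CH2Cl2, rt
Reagents that add atoms: none
Why: Nitroxyl-catalysed oxidation of the primary alcohol stops at the aldehyde and leaves the silyl ether intact.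

Step 19
Reactants: 30 9-bromononanoic acid
Product: 31 (8-carboxyoctyl)triphenylphosphonium bromide
Conditions: PPh3, MeCN, reflux
Reagents that add atoms: triphenylphosphine, c1ccc(cc1)P(c1ccccc1)c1ccccc1
Why: SN2 quaternisation of triphenylphosphine by the primary bromide.

Step 20
Reactants: 31 (8-carboxyoctyl)triphenylphosphonium bromide; 29 7-(tert-butyldimethylsilyloxy)heptanal
Product: 33 (9Z)-16-(tert-butyldimethylsilyloxy)hexadec-9-enoic acid, via phosphonium ylide 32 (not isolated)
Conditions: NaN(SiMe3)2 (2.1 equiv), THF, −78 °C; then 29, −78 °C → rt; aq. HCl to pH 4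
Reagents that add atoms: none
Why: Wittig olefination with a non-stabilised ylide under lithium-free conditions at low temperature should give the Z alkene through the kinetic cis-oxaphosphetane.

Step 21
Reactants: 26 tricyclic allylic alcohol; 33 (9Z)-16-(tert-butyldimethylsilyloxy)hexadec-9-enoic acid
Product: 35 C10 ester of 26 with acid 33 (fully protected target), via mixed anhydride 34 (not isolated)
Conditions: 2,4,6-trichlorobenzoyl chloride, Et3N, THF, rt; then 26, DMAP, toluene, 50 °C
Reagents that add atoms: none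
Why: Yamaguchi esterification: DMAP-mediated acyl transfer from the mixed anhydride should acylate the hindered secondary allylic alcohol with retention at C10.

Step 22
Reactants: 35 fully protected ester
Product: 36 target compound CNP0148862.1
Conditions: CF3CO2H/CH2Cl2/H2O (10:10:1), 0 °C → rt; aq. NaHCO3 wash, re-acidify to pH 4
Reagents that add atoms: water, O
Why: Acid-mediated global deprotection (acetal hydrolysis, cleavage of both tert-butyldimethylsilyl ethers, loss of isobutene from the tert-butyl ester) should free CHO, both CH2OH groups and CO2H without basic conditions that could enolise C2.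

**Compound list**

1 | methyl 2-oxocyclopentane-1-carboxylate | COC(=O)C1CCCC1=O | starting material
2 | methyl 2-oxo-1-(phenylselanyl)cyclopentane-1-carboxylate | COC(=O)C1([Se]c2ccccc2)CCCC1=O | intermediate
3 | methyl 5-oxocyclopent-1-ene-1-carboxylate | COC(=O)C1=CCCC1=O | intermediate
4 | ethyl 2-cyanopropanoate (racemic) | CCOC(=O)C(C)C#N | starting material
5 | methyl 5-(2-cyano-1-ethoxy-1-oxopropan-2-yl)-2-oxocyclopentane-1-carboxylate, keto ester carbon epimeric | C[C@@]([C@@H]1CCC(=O)C1C(=O)OC)(C(=O)OCC)C#N | intermediate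
6 | methyl 5-(2-cyano-1-ethoxy-1-oxopropan-2-yl)-2-(trifluoromethylsulfonyloxy)cyclopent-1-ene-1-carboxylate | C[C@@]([C@@H]1CCC(OS(=O)(=O)C(F)(F)F)=C1C(=O)OC)(C(=O)OCC)C#N | intermediate
7 | methyl 5-(2-cyano-1-ethoxy-1-oxopropan-2-yl)-2-formylcyclopent-1-ene-1-carboxylate | C[C@@]([C@@H]1CCC(C=O)=C1C(=O)OC)(C(=O)OCC)C#N | intermediate
8 | methyl 5-(2-cyano-1-ethoxy-1-oxopropan-2-yl)-2-(dimethoxymethyl)cyclopent-1-ene-1-carboxylate | C[C@@]([C@@H]1CCC(C(OC)OC)=C1C(=O)OC)(C(=O)OCC)C#N | intermediate
9 | methyl 2-(2-cyano-1-ethoxy-1-oxopropan-2-yl)-5-(dimethoxymethyl)cyclopentane-1-carboxylate, all-cis | C[C@@]([C@@H]1CC[C@H](C(OC)OC)[C@@H]1C(=O)OC)(C(=O)OCC)C#N | intermediate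
10 | methyl 2-(2-cyano-1-hydroxypropan-2-yl)-5-(dimethoxymethyl)cyclopentane-1-carboxylate, all-cis | C[C@@]([C@@H]1CC[C@H](C(OC)OC)[C@@H]1C(=O)OC)(CO)C#N | intermediate
11 | tert-butyldimethylsilyl ether of 10 | C[C@@]([C@@H]1CC[C@H](C(OC)OC)[C@@H]1C(=O)OC)(CO[Si](C)(C)C(C)(C)C)C#N | intermediate
12 | lithium ester enolate of 11 | C[C@@]([C@@H]1CC[C@H](C(OC)OC)C1=C([O-])OC)(CO[Si](C)(C)C(C)(C)C)C#N.[Li+] | intermediate
13 | methyl 2-[1-(tert-butyldimethylsilyloxy)-2-cyanopropan-2-yl]-5-(dimethoxymethyl)-1-(pinacolborylmethyl)cyclopentane-1-carboxylate | C[C@@]([C@@H]1CC[C@H](C(OC)OC)[C@@]1(C(=O)OC)CB1OC(C)(C)C(C)(C)O1)(CO[Si](C)(C)C(C)(C)C)C#N | intermediate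
14 | 3-(tert-butyldimethylsilyloxy)-2-[3-(dimethoxymethyl)-2-(hydroxymethyl)-2-(pinacolborylmethyl)cyclopentyl]-2-methylpropanenitrile | C[C@@]([C@@H]1CC[C@H](C(OC)OC)[C@@]1(CO)CB1OC(C)(C)C(C)(C)O1)(CO[Si](C)(C)C(C)(C)C)C#N | intermediate
15 | triethylsilyl ether of 14 | C[C@@]([C@@H]1CC[C@H](C(OC)OC)[C@@]1(CO[Si](CC)(CC)CC)CB1OC(C)(C)C(C)(C)O1)(CO[Si](C)(C)C(C)(C)C)C#N | intermediate
16 | N-(diisobutylalumanyl)aldimine from 15 | C[C@@]([C@@H]1CC[C@H](C(OC)OC)[C@@]1(CO[Si](CC)(CC)CC)CB1OC(C)(C)C(C)(C)O1)(CO[Si](C)(C)C(C)(C)C)C=N[Al](CC(C)C)CC(C)C | intermediate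
17 | 3-(tert-butyldimethylsilyloxy)-2-[3-(dimethoxymethyl)-2-(pinacolborylmethyl)-2-(triethylsilyloxymethyl)cyclopentyl]-2-methylpropanal | C[C@@]([C@@H]1CC[C@H](C(OC)OC)[C@@]1(CO[Si](CC)(CC)CC)CB1OC(C)(C)C(C)(C)O1)(CO[Si](C)(C)C(C)(C)C)C=O | intermediate
18 | tert-butyl 2-(diethoxyphosphoryl)acetate | CCOP(=O)(OCC)CC(=O)OC(C)(C)C | starting material
19 | tert-butyl 2-(diethoxyphosphoryl)-3-hydroxypropanoate | CCOP(=O)(OCC)C(CO)C(=O)OC(C)(C)C | intermediate
20 | tert-butyl 2-(diethoxyphosphoryl)prop-2-enoate | CCOP(=O)(OCC)C(=C)C(=O)OC(C)(C)C | intermediate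
21 | sodium 1-tert-butoxy-2-(diethoxyphosphoryl)-1-oxo-3-(phenylsulfonyl)propan-2-ide | CCOP(=O)(OCC)[C-](CS(=O)(=O)c1ccccc1)C(=O)OC(C)(C)C.[Na+] | intermediate
22 | tert-butyl (2Z)-5-(tert-butyldimethylsilyloxy)-4-[3-(dimethoxymethyl)-2-(pinacolborylmethyl)-2-(triethylsilyloxymethyl)cyclopentyl]-4-methyl-2-(phenylsulfonylmethyl)pent-2-enoate | C[C@@]([C@@H]1CC[C@H](C(OC)OC)[C@@]1(CO[Si](CC)(CC)CC)CB1OC(C)(C)C(C)(C)O1)(CO[Si](C)(C)C(C)(C)C)/C=C(\CS(=O)(=O)c1ccccc1)C(=O)OC(C)(C)C | intermediate
23 | alkoxydimethylsulfonium chloride from 22 | C[C@@]([C@@H]1CC[C@H](C(OC)OC)[C@@]1(CO[S+](C)C)CB1OC(C)(C)C(C)(C)O1)(CO[Si](C)(C)C(C)(C)C)/C=C(\CS(=O)(=O)c1ccccc1)C(=O)OC(C)(C)C.[Cl-] | intermediate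
24 | tert-butyl (2Z)-5-(tert-butyldimethylsilyloxy)-4-[3-(dimethoxymethyl)-2-formyl-2-(pinacolborylmethyl)cyclopentyl]-4-methyl-2-(phenylsulfonylmethyl)pent-2-enoate | C[C@@]([C@@H]1CC[C@H](C(OC)OC)[C@@]1(C=O)CB1OC(C)(C)C(C)(C)O1)(CO[Si](C)(C)C(C)(C)C)/C=C(\CS(=O)(=O)c1ccccc1)C(=O)OC(C)(C)C | intermediate
25 | lithium spiro-alkoxyborate of the cycloheptene aldol (O10–B–C11 five-membered ate complex; C9 sulfone epimers) | C[C@@]1(CO[Si](C)(C)C(C)(C)C)C=C(C(=O)OC(C)(C)C)C(S(=O)(=O)c2ccccc2)[C@@H]2O[B-]3(OC(C)(C)C(C)(C)O3)C[C@@]24[C@@H](C(OC)OC)CC[C@@H]14.[Li+] | intermediate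
26 | tert-butyl 6-(tert-butyldimethylsilyloxymethyl)-2-(dimethoxymethyl)-10-hydroxy-6-methyltricyclo[5.3.1.0^1,5]undec-8-ene-8-carboxylate | C[C@@]1(CO[Si](C)(C)C(C)(C)C)[C@@H]2C[C@]3([C@@H](O)C=C2C(=O)OC(C)(C)C)[C@@H](C(OC)OC)CC[C@@H]13 | intermediate
27 | heptane-1,7-diol | OCCCCCCCO | starting material
28 | 7-(tert-butyldimethylsilyloxy)heptan-1-ol | OCCCCCCCO[Si](C)(C)C(C)(C)C | intermediate
29 | 7-(tert-butyldimethylsilyloxy)heptanal | O=CCCCCCCO[Si](C)(C)C(C)(C)C | intermediate
30 | 9-bromononanoic acid | OC(=O)CCCCCCCCBr | starting material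
31 | (8-carboxyoctyl)triphenylphosphonium bromide | OC(=O)CCCCCCCC[P+](c1ccccc1)(c1ccccc1)c1ccccc1.[Br-] | intermediate
32 | sodium 9-(triphenyl-λ5-phosphanylidene)nonanoate | [Na+].[O-]C(=O)CCCCCCCC=P(c1ccccc1)(c1ccccc1)c1ccccc1 | intermediate
33 | (9Z)-16-(tert-butyldimethylsilyloxy)hexadec-9-enoic acid | OC(=O)CCCCCCC/C=C\CCCCCCO[Si](C)(C)C(C)(C)C | intermediate
34 | (9Z)-16-(tert-butyldimethylsilyloxy)hexadec-9-enoic 2,4,6-trichlorobenzoic anhydride | O=C(CCCCCCC/C=C\CCCCCCO[Si](C)(C)C(C)(C)C)OC(=O)c1c(Cl)cc(Cl)cc1Cl | intermediate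
35 | C10 (9Z)-16-(tert-butyldimethylsilyloxy)hexadec-9-enoate of 26 | C[C@@]1(CO[Si](C)(C)C(C)(C)C)[C@@H]2C[C@]3([C@@H](OC(=O)CCCCCCC/C=C\CCCCCCO[Si](C)(C)C(C)(C)C)C=C2C(=O)OC(C)(C)C)[C@@H](C(OC)OC)CC[C@@H]13 | intermediate
36 | CNP0148862.1 | C[C@@]1(CO)[C@@H]2C[C@]3([C@@H](OC(=O)CCCCCCC/C=C\CCCCCCO)C=C2C(=O)O)[C@@H](C=O)CC[C@@H]13 | target

**Step count and risks**

Total step count: 22. Longest linear sequence: 17 steps (steps 1–12, 14–16, 21, 22).

Steps most likely to fail:

1. Step 16 (Proposed new method). The alkoxide-bound borate may be oxidised too slowly. The C11 radical has to close a five-membered ring trans-fused to ring A, so it may be reduced or lose boron by protonation before it cyclises. Reversal of the aldol, or attack of the allyl sulfonyl anion through C7, would also divert material. Fallback (known reactions, stepwise): from 24, LiN(SiMe3)2 at −78 °C followed by Et3SiOTf should give the triethylsilyl-protected cycloheptene aldol F1. Aqueous KHF2 in MeOH converts its boronic ester into the potassium trifluoroborate F2. Photoredox oxidation with 9-mesityl-10-methylacridinium perchlorate under blue light (radical allylation of an alkyltrifluoroborate by an allyl sulfone, here intramolecular) gives the tricyclic triethylsilyl ether F3. PPTS in MeOH removes the triethylsilyl group and returns to 26.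

2. Step 2. The catalyst may not discriminate the two faces of the prochiral cyano-ester enolate (epimer mixture at future C6), and the adduct may revert by retro-Michael reaction. Fallback: from 4, TBSOTf/Et3N gives the silyl ketene acetal F4. A Mukaiyama–Michael addition of F4 to 3 on a chiral Lewis acid, Cu(OTf)2 with tert-butyl-bis(oxazoline) (enantiomer chosen for the configuration of F5; the keto ester chelated to divalent copper), gives the silyl enol ether F5. Aqueous citric acid hydrolyses F5 and returns to 5.

3. Step 14. Olefination of the neopentyl aldehyde may be slow enough for the sulfinate adduct to revert and the phosphonoacrylate to oligomerise, with loss of alkene geometry. Fallback: from 17, hydroalumination of tert-butyl propiolate (i-Bu2AlH, N-methylmorpholine N-oxide, THF) and addition of the vinylalane to 17 gives the Morita–Baylis–Hillman-type alcohol F6. Ac2O/DMAP gives the allylic acetate F7. PhSO2Na in DMF (SN2′ displacement) returns to 22.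

**Further compounds**

F1 | step 16 | triethylsilyl ether of the cycloheptene aldol (boronic ester intact) | C[C@@]1(CO[Si](C)(C)C(C)(C)C)C=C(C(=O)OC(C)(C)C)C(S(=O)(=O)c2ccccc2)[C@H](O[Si](CC)(CC)CC)[C@@]3(CB2OC(C)(C)C(C)(C)O2)[C@@H](C(OC)OC)CC[C@@H]13
F2 | step 16 | potassium trifluoroborate from F1 | C[C@@]1(CO[Si](C)(C)C(C)(C)C)C=C(C(=O)OC(C)(C)C)C(S(=O)(=O)c2ccccc2)[C@H](O[Si](CC)(CC)CC)[C@@]3(C[B-](F)(F)F)[C@@H](C(OC)OC)CC[C@@H]13.[K+]
F3 | step 16 | C10 triethylsilyl ether of 26 | C[C@@]1(CO[Si](C)(C)C(C)(C)C)[C@@H]2C[C@]3([C@@H](O[Si](CC)(CC)CC)C=C2C(=O)OC(C)(C)C)[C@@H](C(OC)OC)CC[C@@H]13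
F4 | step 2 | 3-(tert-butyldimethylsilyloxy)-3-ethoxy-2-methylprop-2-enenitrile | CCOC(O[Si](C)(C)C(C)(C)C)=C(C)C#N
F5 | step 2 | tert-butyldimethylsilyl enol ether of 5 | C[C@@]([C@@H]1CCC(O[Si](C)(C)C(C)(C)C)=C1C(=O)OC)(C(=O)OCC)C#N
F6 | step 14 | tert-butyl 2-methylidene-3-hydroxy-4-methyl-pentanoate adduct of 17 (carbinol epimers) | C[C@@]([C@@H]1CC[C@H](C(OC)OC)[C@@]1(CO[Si](CC)(CC)CC)CB1OC(C)(C)C(C)(C)O1)(CO[Si](C)(C)C(C)(C)C)C(O)C(=C)C(=O)OC(C)(C)C
F7 | step 14 | acetate of F6 | C[C@@]([C@@H]1CC[C@H](C(OC)OC)[C@@]1(CO[Si](CC)(CC)CC)CB1OC(C)(C)C(C)(C)O1)(CO[Si](C)(C)C(C)(C)C)C(OC(C)=O)C(=C)C(=O)OC(C)(C)C
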